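**Retrosynthetic overview**

1. Feature: the free hydroxyl at C2 of the benzoyl ring (ortho to the ketone carbon) and the O1–C2 bond of the benzofuran. With the benzoyl-ring oxygen bonded to benzofuran C2 in place of the furan oxygen, the same atoms form a 2,3-diaryl-4H-chromen-4-one (a 3-arylflavone).
2. Last skeletal event: the benzofuran O1–C2 bond, made by opening the pyranone of a 3-(2,4-dihydroxyphenyl)flavone at C2 and reclosing through the ortho hydroxyl of the C3 aryl group. The furan ring is closed last and the pyranone ring is given up.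
3. Flavone: C3–aryl bond by Suzuki coupling of a flavonol triflate with a boronate from 4-bromoresorcinol; pyranone ring by Claisen–Schmidt condensation and Algar–Flynn–Oyamada oxidation of an acetophenone with a coumarin-bearing benzaldehyde.
4. Coumarin ring (formed first) by esterification and intramolecular Knoevenagel condensation of a salicylaldehyde with a formylated arylacetic acid made from 2,4-dihydroxyphenylacetic acid.
5. Both 1,1-dimethylallyl groups by aromatic Claisen rearrangement of the 4-O-prenyl ethers of 2,4-dihydroxyacetophenone and 2,4-dihydroxybenzaldehyde. Ring order: coumarin, pyranone, furan.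

Key step: step 20

Remark: the target has no stereocentre. The two hydroxyls of the ring that becomes the benzofuran benzo ring are carried as tert-butyldimethylsilyl (TBS) ethers and both freed before the ring switch; the other four are carried as methoxymethyl (MOM) ethers, so the benzofuran 6-hydroxyl is already free after the key step.

**Route**

Step 1
Reactants: 1 1-(2,4-dihydroxyphenyl)ethanone
Product: 2 1-[2-hydroxy-4-(3-methylbut-2-enyloxy)phenyl]ethanone
Conditions: prenyl bromide (1.1 equiv), K2CO3, acetone, reflux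
Reagents that add atoms: 1-bromo-3-methylbut-2-ene, CC(C)=CCBr
Why: Williamson etherification, in which the 2-hydroxyl is held in a hydrogen bond to the acetyl oxygen so that only the 4-hydroxyl should be alkylated.

Step 2
Reactants: 2 1-[2-hydroxy-4-(3-methylbut-2-enyloxy)phenyl]ethanone
Product: 3 1-[2-(tert-butyldimethylsilyloxy)-4-(3-methylbut-2-enyloxy)phenyl]ethanone
Conditions: TBSCl, imidazole, DMF, rt
Reagents that add atoms: tert-butyldimethylsilyl chloride, CC(C)(C)[Si](C)(C)Cl
Why: Imidazole-promoted silylation of the chelated phenol removes the hydrogen bond that would steer the coming rearrangement to C3 and places a bulky group next to C3.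

Step 3
Reactants: 3 1-[2-(tert-butyldimethylsilyloxy)-4-(3-methylbut-2-enyloxy)phenyl]ethanone
Product: 4 1-[2-(tert-butyldimethylsilyloxy)-4-hydroxy-5-(2-methylbut-3-en-2-yl)phenyl]ethanone
Conditions: PhNEt2, 190 °C, argon, sealed tube, short reaction time
Reagents that add atoms: none
Why: Aromatic Claisen rearrangement, a [3,3]-sigmatropic shift that delivers the prenyl group with allylic inversion as a 1,1-dimethylallyl group to an ortho carbon, where C5 should be preferred over C3, which lies between two oxygen substituents (as in the known rearrangements of 2-alkoxy-4-prenyloxy aryl carbonyl compounds).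

Step 4
Reactants: 4 1-[2-(tert-butyldimethylsilyloxy)-4-hydroxy-5-(2-methylbut-3-en-2-yl)phenyl]ethanone
Product: 6 1-[2-hydroxy-4-(methoxymethoxy)-5-(2-methylbut-3-en-2-yl)phenyl]ethanone, via silyl MOM ether 5 (not isolated)
Conditions: MOMCl, iPr2NEt, CH2Cl2, 0 → 40 °C; then MeOH, K2CO3, rt
Reagents that add atoms: chloromethyl methyl ether, COCCl
Why: MOM etherification of the new phenol followed in the same flask by base-mediated methanolysis of the aryl silyl ether, which should be fast because the leaving phenoxide is ortho to the carbonyl group.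

Step 5
Reactants: 7 2,4-dihydroxybenzaldehyde
Product: 8 2-hydroxy-4-(3-methylbut-2-enyloxy)benzaldehyde
Conditions: prenyl bromide (1.1 equiv), K2CO3, acetone, reflux
Reagents that add atoms: 1-bromo-3-methylbut-2-ene, CC(C)=CCBr
Why: Williamson etherification, selective for the 4-hydroxyl because the 2-hydroxyl is hydrogen-bonded to the formyl oxygen.

Step 6
Reactants: 8 2-hydroxy-4-(3-methylbut-2-enyloxy)benzaldehyde
Product: 9 2-(tert-butyldimethylsilyloxy)-4-(3-methylbut-2-enyloxy)benzaldehyde
Conditions: TBSCl, imidazole, DMF, rt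
Reagents that add atoms: tert-butyldimethylsilyl chloride, CC(C)(C)[Si](C)(C)Cl
Why: Silylation of the chelated phenol, for the same regiochemical reason as in step 2.

Step 7
Reactants: 9 2-(tert-butyldimethylsilyloxy)-4-(3-methylbut-2-enyloxy)benzaldehyde
Product: 10 2-(tert-butyldimethylsilyloxy)-4-hydroxy-5-(2-methylbut-3-en-2-yl)benzaldehyde
Conditions: PhNEt2, 190 °C, argon, sealed tube, short reaction time
Reagents that add atoms: none
Why: Aromatic Claisen rearrangement ([3,3]-sigmatropic, allylic inversion) to the unhindered C5, the course known for 2-alkoxy-4-prenyloxybenzaldehydes.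

Step 8
Reactants: 10 2-(tert-butyldimethylsilyloxy)-4-hydroxy-5-(2-methylbut-3-en-2-yl)benzaldehyde
Product: 12 2-hydroxy-4-(methoxymethoxy)-5-(2-methylbut-3-en-2-yl)benzaldehyde, via silyl MOM ether 11 (not isolated)
Conditions: MOMCl, iPr2NEt, CH2Cl2, 0 → 40 °C; then MeOH, K2CO3, rt
Reagents that add atoms: chloromethyl methyl ether, COCCl
Why: MOM etherification followed by in-flask methanolysis of the activated aryl silyl ether, as in step 4.

Step 9
Reactants: 13 2-(2,4-dihydroxyphenyl)acetic acid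
Product: 14 methyl 2-(2,4-dihydroxyphenyl)acetate
Conditions: MeOH, H2SO4 (cat.), reflux
Reagents that add atoms: methanol, CO
Why: Fischer esterification, which also blocks lactonisation to the benzofuranone in the next step.

Step 10
Reactants: 14 methyl 2-(2,4-dihydroxyphenyl)acetate
Product: 16 methyl 2-(5-formyl-2,4-dihydroxyphenyl)acetate, via iminium salt 15 (not isolated)
Conditions: POCl3, DMF, MeCN, 0 °C → rt; then H2O, 50 °C
Reagents that add atoms: N,N-dimethylformamide, CN(C)C=O; water, O
Why: Vilsmeier–Haack formylation, in which the chloroiminium ion should attack C5 (para to the 2-hydroxyl, ortho to the 4-hydroxyl, and not flanked by two oxygens as C3 is) before water hydrolyses the iminium salt.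

Step 11
Reactants: 16 methyl 2-(5-formyl-2,4-dihydroxyphenyl)acetate
Product: 17 methyl 2-[5-formyl-2,4-bis(methoxymethoxy)phenyl]acetate
Conditions: MOMCl (3 equiv), iPr2NEt, CH2Cl2, 0 °C → reflux
Reagents that add atoms: chloromethyl methyl ether, COCCl
Why: MOM etherification of both phenols, with excess reagent and time allowed for the formyl-chelated one.

Step 12
Reactants: 17 methyl 2-[5-formyl-2,4-bis(methoxymethoxy)phenyl]acetate
Product: 18 2-[5-formyl-2,4-bis(methoxymethoxy)phenyl]acetic acid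
Conditions: LiOH·H2O, THF/H2O, 0 °C; then 0.5 M HCl to pH 4, 0 °C
Reagents that add atoms: lithium hydroxide, [Li+].[OH-]
Why: Saponification of the unhindered aliphatic methyl ester, which the non-enolisable aldehyde and the MOM ethers should tolerate when the base is cold and the work-up is held at pH 4.

Step 13
Reactants: 12 2-hydroxy-4-(methoxymethoxy)-5-(2-methylbut-3-en-2-yl)benzaldehyde; 18 2-[5-formyl-2,4-bis(methoxymethoxy)phenyl]acetic acid
Product: 20 2,4-bis(methoxymethoxy)-5-[7-(methoxymethoxy)-6-(2-methylbut-3-en-2-yl)-2-oxo-2H-chromen-3-yl]benzaldehyde, via aryl ester 19 (not isolated)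
Conditions: EDC·HCl, DMAP (cat.), CH2Cl2, 0 °C → rt; then DBU, rt
Reagents that add atoms: none
Why: Steglich esterification of the phenol of 12 followed by base-induced intramolecular Knoevenagel condensation of the aryl acetate methylene with the ortho formyl group (the Perkin–Oglialoro-type route to 3-arylcoumarins), while the other formyl group is deactivated by two alkoxy donors and could react only intermolecularly.

Step 14
Reactants: 21 4-bromobenzene-1,3-diol
Product: 22 1-bromo-2,4-bis(tert-butyldimethylsilyloxy)benzene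
Conditions: TBSCl (2.4 equiv), imidazole, DMF, rt
Reagents that add atoms: tert-butyldimethylsilyl chloride, CC(C)(C)[Si](C)(C)Cl
Why: Silylation of both phenols gives ethers that are orthogonal to MOM ethers and need no differentiation of the two hydroxyls.

Step 15
Reactants: 22 1-bromo-2,4-bis(tert-butyldimethylsilyloxy)benzene
Product: 23 2-[2,4-bis(tert-butyldimethylsilyloxy)phenyl]-4,4,5,5-tetramethyl-1,3,2-dioxaborolane
Conditions: B2pin2, PdCl2(dppf) (3 mol %), KOAc, 1,4-dioxane, 90 °C
Reagents that add atoms: bis(pinacolato)diboron, CC1(C)OB(B2OC(C)(C)C(C)(C)O2)OC1(C)C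
Why: Miyaura borylation, chosen over bromine–lithium exchange because an ortho-silyloxy aryllithium would suffer silyl migration from oxygen to carbon.

Step 16
Reactants: 6 1-[2-hydroxy-4-(methoxymethoxy)-5-(2-methylbut-3-en-2-yl)phenyl]ethanone; 20 2,4-bis(methoxymethoxy)-5-[7-(methoxymethoxy)-6-(2-methylbut-3-en-2-yl)-2-oxo-2H-chromen-3-yl]benzaldehyde
Product: 26 2-{2,4-bis(methoxymethoxy)-5-[7-(methoxymethoxy)-6-(2-methylbut-3-en-2-yl)-2-oxo-2H-chromen-3-yl]phenyl}-3-hydroxy-7-(methoxymethoxy)-6-(2-methylbut-3-en-2-yl)-4H-chromen-4-one, via seco-chalcone acid 24 (not isolated), via seco-flavonol acid 25 (not isolated)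
Conditions: KOH (aq.), EtOH/THF, rt; then 30% H2O2, 0 °C → rt; then AcOH to pH 5
Reagents that add atoms: hydrogen peroxide, OO
Why: One-pot Claisen–Schmidt condensation and Algar–Flynn–Oyamada oxidation, in which the 2'-hydroxychalcone with unsubstituted C6' should give the flavonol and not an aurone, the lactone opens to the (Z)-coumarinate in the alkaline medium and closes again on acidification, and the isolated terminal alkenes are inert to the nucleophilic oxidant.

Step 17
Reactants: 26 2-{2,4-bis(methoxymethoxy)-5-[7-(methoxymethoxy)-6-(2-methylbut-3-en-2-yl)-2-oxo-2H-chromen-3-yl]phenyl}-3-hydroxy-7-(methoxymethoxy)-6-(2-methylbut-3-en-2-yl)-4H-chromen-4-one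
Product: 27 2-{2,4-bis(methoxymethoxy)-5-[7-(methoxymethoxy)-6-(2-methylbut-3-en-2-yl)-2-oxo-2H-chromen-3-yl]phenyl}-7-(methoxymethoxy)-6-(2-methylbut-3-en-2-yl)-4-oxo-4H-chromen-3-yl trifluoromethanesulfonate
Conditions: PhNTf2, K2CO3, DMF, 0 °C → rt
Reagents that add atoms: N-phenylbis(trifluoromethanesulfonimide), O=S(=O)(N(c1ccccc1)S(=O)(=O)C(F)(F)F)C(F)(F)F
Why: O-sulfonylation of the acidic enolic 3-hydroxyl with a mild triflating agent that leaves MOM ethers, lactone and alkenes untouched.

Step 18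
Reactants: 27 2-{2,4-bis(methoxymethoxy)-5-[7-(methoxymethoxy)-6-(2-methylbut-3-en-2-yl)-2-oxo-2H-chromen-3-yl]phenyl}-7-(methoxymethoxy)-6-(2-methylbut-3-en-2-yl)-4-oxo-4H-chromen-3-yl trifluoromethanesulfonate; 23 2-[2,4-bis(tert-butyldimethylsilyloxy)phenyl]-4,4,5,5-tetramethyl-1,3,2-dioxaborolane
Product: 28 2-{2,4-bis(methoxymethoxy)-5-[7-(methoxymethoxy)-6-(2-methylbut-3-en-2-yl)-2-oxo-2H-chromen-3-yl]phenyl}-3-[2,4-bis(tert-butyldimethylsilyloxy)phenyl]-7-(methoxymethoxy)-6-(2-methylbut-3-en-2-yl)-4H-chromen-4-one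
Conditions: Pd(OAc)2 (5 mol %), SPhos (10 mol %), K3PO4·H2O, toluene, 90 °C
Reagents that add atoms: none
Why: Suzuki–Miyaura coupling of the chromone 3-triflate (a known class of coupling partner), with the bulky electron-rich ligand SPhos to cope with the ortho-substituted partners and a nearly anhydrous phosphate base to spare the silyl ethers.

Step 19
Reactants: 28 2-{2,4-bis(methoxymethoxy)-5-[7-(methoxymethoxy)-6-(2-methylbut-3-en-2-yl)-2-oxo-2H-chromen-3-yl]phenyl}-3-[2,4-bis(tert-butyldimethylsilyloxy)phenyl]-7-(methoxymethoxy)-6-(2-methylbut-3-en-2-yl)-4H-chromen-4-one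
Product: 29 2-{2,4-bis(methoxymethoxy)-5-[7-(methoxymethoxy)-6-(2-methylbut-3-en-2-yl)-2-oxo-2H-chromen-3-yl]phenyl}-3-(2,4-dihydroxyphenyl)-7-(methoxymethoxy)-6-(2-methylbut-3-en-2-yl)-4H-chromen-4-one
Conditions: TBAF, AcOH (1:1), THF, 0 °C
Reagents that add atoms: none
Why: Fluoride-induced cleavage of the two aryl silyl ethers, buffered with acetic acid so that no phenoxide or free base is present that could start the ring switch before the flavone is isolated.

Step 20
Reactants: 29 2-{2,4-bis(methoxymethoxy)-5-[7-(methoxymethoxy)-6-(2-methylbut-3-en-2-yl)-2-oxo-2H-chromen-3-yl]phenyl}-3-(2,4-dihydroxyphenyl)-7-(methoxymethoxy)-6-(2-methylbut-3-en-2-yl)-4H-chromen-4-one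
Product: 31 3-{5-[6-hydroxy-3-(2-hydroxy-4-(methoxymethoxy)-5-(2-methylbut-3-en-2-yl)benzoyl)-1-benzofuran-2-yl]-2,4-bis(methoxymethoxy)phenyl}-7-(methoxymethoxy)-6-(2-methylbut-3-en-2-yl)-2H-chromen-2-one, via enaminone 30 (not isolated)
Conditions: pyrrolidine (0.3 equiv), EtOH, 60 °C, argon
Reagents that add atoms: none
Why: Proposed new method: pyrrolidine should add to C2 of the 4H-chromen-4-one and expel the ring oxygen O1 as the phenoxide of ring A, giving enaminone 30, in which the former C2 is the iminium-type carbon of a vinylogous amide and the former C4 is a ketone deactivated both as the vinylogous amide carbonyl and by the hydrogen bond from the new ortho hydroxyl; the 2-hydroxyl of the 2,4-dihydroxyphenyl group on C3 then adds to that carbon and pyrrolidine leaves, which forms the O1–C2 bond of the benzofuran and returns the catalyst. The closest known reaction type is the amine-mediated opening and reclosure of 2-unsubstituted 3-(2-hydroxyaryl)chromones to 3-(2-hydroxybenzoyl)benzofurans, one of the nucleophile-induced ring transformations of chromones, which has not been shown on a 2-aryl (flavone) substrate. The furan ring closes by 5-exo-trig addition of the phenol oxygen to the C=N+ form of the enaminone, and loss of the amine then makes the ring aromatic. No stereocentre is formed. The step needs closure at the former C2 and not at the ketone carbon, and a forward and not a backward course: the first is secured by the iminium activation of C2 against the deactivated ketone and by the fact that the only free ortho phenol within reach of C2 is the one on the C3 aryl group (the ortho oxygen of the C2 aryl group is a MOM ether), the second by the gain of the aromatic benzofuran and of the strong O–H···O=C hydrogen bond in the liberated 2-hydroxybenzoyl group. The phenoxide of 29 can reach the same product by direct conjugate addition to C2 and β-elimination of the ring-A phenoxide, so the amine and the base pathways converge.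

Step 21
Reactants: 31 3-{5-[6-hydroxy-3-(2-hydroxy-4-(methoxymethoxy)-5-(2-methylbut-3-en-2-yl)benzoyl)-1-benzofuran-2-yl]-2,4-bis(methoxymethoxy)phenyl}-7-(methoxymethoxy)-6-(2-methylbut-3-en-2-yl)-2H-chromen-2-one
Product: 32 3-{5-[3-(2,4-dihydroxy-5-(2-methylbut-3-en-2-yl)benzoyl)-6-hydroxy-1-benzofuran-2-yl]-2,4-dihydroxyphenyl}-7-hydroxy-6-(2-methylbut-3-en-2-yl)-2H-chromen-2-one
Conditions: HCl (1 M in MeOH), THF, 0 °C → rt, stopped at full conversion
Reagents that add atoms: none
Why: Acid-catalysed acetal exchange with methanol should remove the four aryl MOM ethers, while the monosubstituted alkene of each 1,1-dimethylallyl group would have to protonate to a secondary cation and should survive brief, cold, dilute acid, as ortho-(1,1-dimethylallyl)phenols are known to do in alcoholic HCl.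

**Compound list**

1 | 1-(2,4-dihydroxyphenyl)ethanone (2,4-dihydroxyacetophenone) | CC(=O)c1ccc(O)cc1O | starting material
2 | 1-[2-hydroxy-4-(3-methylbut-2-enyloxy)phenyl]ethanone | CC(=O)c1ccc(OCC=C(C)C)cc1O | intermediate
3 | 1-[2-(tert-butyldimethylsilyloxy)-4-(3-methylbut-2-enyloxy)phenyl]ethanone | CC(=O)c1ccc(OCC=C(C)C)cc1O[Si](C)(C)C(C)(C)C | intermediate
4 | 1-[2-(tert-butyldimethylsilyloxy)-4-hydroxy-5-(2-methylbut-3-en-2-yl)phenyl]ethanone | CC(=O)c1cc(C(C)(C)C=C)c(O)cc1O[Si](C)(C)C(C)(C)C | intermediate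
5 | 1-[2-(tert-butyldimethylsilyloxy)-4-(methoxymethoxy)-5-(2-methylbut-3-en-2-yl)phenyl]ethanone (not isolated) | CC(=O)c1cc(C(C)(C)C=C)c(OCOC)cc1O[Si](C)(C)C(C)(C)C | intermediate
6 | 1-[2-hydroxy-4-(methoxymethoxy)-5-(2-methylbut-3-en-2-yl)phenyl]ethanone | CC(=O)c1cc(C(C)(C)C=C)c(OCOC)cc1O | intermediate
7 | 2,4-dihydroxybenzaldehyde | O=Cc1ccc(O)cc1O | starting material
8 | 2-hydroxy-4-(3-methylbut-2-enyloxy)benzaldehyde | O=Cc1ccc(OCC=C(C)C)cc1O | intermediate
9 | 2-(tert-butyldimethylsilyloxy)-4-(3-methylbut-2-enyloxy)benzaldehyde | O=Cc1ccc(OCC=C(C)C)cc1O[Si](C)(C)C(C)(C)C | intermediate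
10 | 2-(tert-butyldimethylsilyloxy)-4-hydroxy-5-(2-methylbut-3-en-2-yl)benzaldehyde | O=Cc1cc(C(C)(C)C=C)c(O)cc1O[Si](C)(C)C(C)(C)C | intermediate
11 | 2-(tert-butyldimethylsilyloxy)-4-(methoxymethoxy)-5-(2-methylbut-3-en-2-yl)benzaldehyde (not isolated) | O=Cc1cc(C(C)(C)C=C)c(OCOC)cc1O[Si](C)(C)C(C)(C)C | intermediate
12 | 2-hydroxy-4-(methoxymethoxy)-5-(2-methylbut-3-en-2-yl)benzaldehyde | O=Cc1cc(C(C)(C)C=C)c(OCOC)cc1O | intermediate
13 | 2-(2,4-dihydroxyphenyl)acetic acid | O=C(O)Cc1ccc(O)cc1O | starting material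
14 | methyl 2-(2,4-dihydroxyphenyl)acetate | COC(=O)Cc1ccc(O)cc1O | intermediate
15 | [2,4-dihydroxy-5-(2-methoxy-2-oxoethyl)benzylidene]dimethylammonium chloride (not isolated) | COC(=O)Cc1cc(C=[N+](C)C)c(O)cc1O.[Cl-] | intermediate
16 | methyl 2-(5-formyl-2,4-dihydroxyphenyl)acetate | COC(=O)Cc1cc(C=O)c(O)cc1O | intermediate
17 | methyl 2-[5-formyl-2,4-bis(methoxymethoxy)phenyl]acetate | COC(=O)Cc1cc(C=O)c(OCOC)cc1OCOC | intermediate
18 | 2-[5-formyl-2,4-bis(methoxymethoxy)phenyl]acetic acid | O=C(O)Cc1cc(C=O)c(OCOC)cc1OCOC | intermediate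
19 | 2-formyl-5-(methoxymethoxy)-4-(2-methylbut-3-en-2-yl)phenyl 2-[5-formyl-2,4-bis(methoxymethoxy)phenyl]acetate (not isolated) | O=Cc1cc(C(C)(C)C=C)c(OCOC)cc1OC(=O)Cc1cc(C=O)c(OCOC)cc1OCOC | intermediate
20 | 2,4-bis(methoxymethoxy)-5-[7-(methoxymethoxy)-6-(2-methylbut-3-en-2-yl)-2-oxo-2H-chromen-3-yl]benzaldehyde | O=Cc1cc(-c2cc3cc(C(C)(C)C=C)c(OCOC)cc3oc2=O)c(OCOC)cc1OCOC | intermediate
21 | 4-bromobenzene-1,3-diol (4-bromoresorcinol) | Oc1ccc(Br)c(O)c1 | starting material
22 | 1-bromo-2,4-bis(tert-butyldimethylsilyloxy)benzene | CC(C)(C)[Si](C)(C)Oc1ccc(Br)c(O[Si](C)(C)C(C)(C)C)c1 | intermediate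
23 | 2-[2,4-bis(tert-butyldimethylsilyloxy)phenyl]-4,4,5,5-tetramethyl-1,3,2-dioxaborolane | CC(C)(C)[Si](C)(C)Oc1ccc(B2OC(C)(C)C(C)(C)O2)c(O[Si](C)(C)C(C)(C)C)c1 | intermediate
24 | (Z)-3-[2-hydroxy-4-(methoxymethoxy)-5-(2-methylbut-3-en-2-yl)phenyl]-2-[5-{(E)-3-[2-hydroxy-4-(methoxymethoxy)-5-(2-methylbut-3-en-2-yl)phenyl]-3-oxoprop-1-enyl}-2,4-bis(methoxymethoxy)phenyl]prop-2-enoic acid (lactone-opened chalcone, potassium salt in the flask, not isolated) | OC(=O)/C(=C\c1cc(C(C)(C)C=C)c(OCOC)cc1O)c1cc(/C=C/C(=O)c2cc(C(C)(C)C=C)c(OCOC)cc2O)c(OCOC)cc1OCOC | intermediate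
25 | (Z)-2-[5-{3-hydroxy-7-(methoxymethoxy)-6-(2-methylbut-3-en-2-yl)-4-oxo-4H-chromen-2-yl}-2,4-bis(methoxymethoxy)phenyl]-3-[2-hydroxy-4-(methoxymethoxy)-5-(2-methylbut-3-en-2-yl)phenyl]prop-2-enoic acid (lactone-opened flavonol, potassium salt in the flask, not isolated) | OC(=O)/C(=C\c1cc(C(C)(C)C=C)c(OCOC)cc1O)c1cc(-c2oc3cc(OCOC)c(C(C)(C)C=C)cc3c(=O)c2O)c(OCOC)cc1OCOC | intermediate
26 | 2-{2,4-bis(methoxymethoxy)-5-[7-(methoxymethoxy)-6-(2-methylbut-3-en-2-yl)-2-oxo-2H-chromen-3-yl]phenyl}-3-hydroxy-7-(methoxymethoxy)-6-(2-methylbut-3-en-2-yl)-4H-chromen-4-one | O=c1c(O)c(-c2cc(-c3cc4cc(C(C)(C)C=C)c(OCOC)cc4oc3=O)c(OCOC)cc2OCOC)oc2cc(OCOC)c(C(C)(C)C=C)cc12 | intermediate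
27 | 2-{2,4-bis(methoxymethoxy)-5-[7-(methoxymethoxy)-6-(2-methylbut-3-en-2-yl)-2-oxo-2H-chromen-3-yl]phenyl}-7-(methoxymethoxy)-6-(2-methylbut-3-en-2-yl)-4-oxo-4H-chromen-3-yl trifluoromethanesulfonate | O=c1c(OS(=O)(=O)C(F)(F)F)c(-c2cc(-c3cc4cc(C(C)(C)C=C)c(OCOC)cc4oc3=O)c(OCOC)cc2OCOC)oc2cc(OCOC)c(C(C)(C)C=C)cc12 | intermediate
28 | 2-{2,4-bis(methoxymethoxy)-5-[7-(methoxymethoxy)-6-(2-methylbut-3-en-2-yl)-2-oxo-2H-chromen-3-yl]phenyl}-3-[2,4-bis(tert-butyldimethylsilyloxy)phenyl]-7-(methoxymethoxy)-6-(2-methylbut-3-en-2-yl)-4H-chromen-4-one | O=c1c(-c2ccc(O[Si](C)(C)C(C)(C)C)cc2O[Si](C)(C)C(C)(C)C)c(-c2cc(-c3cc4cc(C(C)(C)C=C)c(OCOC)cc4oc3=O)c(OCOC)cc2OCOC)oc2cc(OCOC)c(C(C)(C)C=C)cc12 | intermediate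
29 | 2-{2,4-bis(methoxymethoxy)-5-[7-(methoxymethoxy)-6-(2-methylbut-3-en-2-yl)-2-oxo-2H-chromen-3-yl]phenyl}-3-(2,4-dihydroxyphenyl)-7-(methoxymethoxy)-6-(2-methylbut-3-en-2-yl)-4H-chromen-4-one (precursor of the key step) | O=c1c(-c2ccc(O)cc2O)c(-c2cc(-c3cc4cc(C(C)(C)C=C)c(OCOC)cc4oc3=O)c(OCOC)cc2OCOC)oc2cc(OCOC)c(C(C)(C)C=C)cc12 | intermediate
30 | 2-(2,4-dihydroxyphenyl)-1-[2-hydroxy-4-(methoxymethoxy)-5-(2-methylbut-3-en-2-yl)phenyl]-3-{2,4-bis(methoxymethoxy)-5-[7-(methoxymethoxy)-6-(2-methylbut-3-en-2-yl)-2-oxo-2H-chromen-3-yl]phenyl}-3-(pyrrolidin-1-yl)prop-2-en-1-one (enaminone, alkene geometry not fixed, not isolated) | O=C(C(c1ccc(O)cc1O)=C(N1CCCC1)c1cc(-c2cc3cc(C(C)(C)C=C)c(OCOC)cc3oc2=O)c(OCOC)cc1OCOC)c1cc(C(C)(C)C=C)c(OCOC)cc1O | intermediate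
31 | 3-{5-[6-hydroxy-3-(2-hydroxy-4-(methoxymethoxy)-5-(2-methylbut-3-en-2-yl)benzoyl)-1-benzofuran-2-yl]-2,4-bis(methoxymethoxy)phenyl}-7-(methoxymethoxy)-6-(2-methylbut-3-en-2-yl)-2H-chromen-2-one (product of the key step) | C=CC(C)(C)c1cc(C(=O)c2c(-c3cc(-c4cc5cc(C(C)(C)C=C)c(OCOC)cc5oc4=O)c(OCOC)cc3OCOC)oc3cc(O)ccc23)c(O)cc1OCOC | intermediate
32 | 3-{5-[3-(2,4-dihydroxy-5-(2-methylbut-3-en-2-yl)benzoyl)-6-hydroxy-1-benzofuran-2-yl]-2,4-dihydroxyphenyl}-7-hydroxy-6-(2-methylbut-3-en-2-yl)-2H-chromen-2-one (CNP0319672.0) | C=CC(C)(C)c1cc(C(=O)c2c(-c3cc(-c4cc5cc(C(C)(C)C=C)c(O)cc5oc4=O)c(O)cc3O)oc3cc(O)ccc23)c(O)cc1O | target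

**Totals**

Total step count: 21.
Longest linear sequence: 11 steps (steps 5, 6, 7, 8, 13, 16, 17, 18, 19, 20, 21).

**Steps most likely to fail**

Step 20 (ring switch). The flavone may resist opening, because C2 carries an aryl group and is more hindered and less electrophilic than in 2-unsubstituted chromones. Alternatively the opening may be reversible with the equilibrium resting on the chromone side, so that no benzofuran accumulates.
Fallback, from 29 back to 31, in two known operations. Aqueous KOH in EtOH at 50 °C should open the pyranone by hydroxide addition at C2, the classical alkaline fission of flavones to 1-(2-hydroxyaryl)-1,3-diketones. Acidification with AcOH to pH 5, which also recloses the lactone opened alongside, should give 2-(2,4-dihydroxyphenyl)-1-[2-hydroxy-4-(methoxymethoxy)-5-(2-methylbut-3-en-2-yl)phenyl]-3-{2,4-bis(methoxymethoxy)-5-[7-(methoxymethoxy)-6-(2-methylbut-3-en-2-yl)-2-oxo-2H-chromen-3-yl]phenyl}propane-1,3-dione F1. F1 is then cyclodehydrated with PPTS (cat.) in toluene over molecular sieves at 50 °C, the known closure of 2-(2-hydroxyaryl)-1,3-dicarbonyl compounds to 3-acylbenzofurans. The free resorcinol hydroxyl should add to the non-chelated ketone of the central ring in preference to the hydrogen-bonded 2-hydroxyaryl ketone, and water removal makes the furan closure irreversible. Reclosure through the ring-A phenol only returns 29, which is recycled.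

Step 7 (Claisen rearrangement of 9). Part of the material may rearrange to C3 between the two oxygens. At 190 °C the first-formed 1,1-dimethylallyl phenol may rearrange further (abnormal Claisen shift to a 1,2-dimethylallyl group, or ring closure of the new phenol onto the alkene). The prenyl group may also simply be lost.
Fallback, from 7 back to 12, fixing the position with a halogen and bringing in the branched group by cross-coupling. Br2 in AcOH should brominate 7 at C5 to 5-bromo-2,4-dihydroxybenzaldehyde F2. MOMCl and K2CO3 in acetone should etherify only the non-chelated hydroxyl to 5-bromo-2-hydroxy-4-(methoxymethoxy)benzaldehyde F3. A ligand-controlled γ-selective Suzuki–Miyaura coupling of F3 with 3-methylbut-2-enylboronic acid pinacol ester (Pd(OAc)2, bulky dialkylbiarylphosphine, aq. K3PO4, THF, 40–70 °C), which forms the C–C bond at the tertiary allyl terminus, should give 12 directly. Steps 5 to 8 then fall away.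

Step 3 (Claisen rearrangement of 3). The same processes as in step 7 apply: migration to C3, onward rearrangement or cyclisation of the product at high temperature, and loss of the prenyl group.
Fallback, from 1 back to 6. Br2 in AcOH should brominate 1 at C5 to 1-(5-bromo-2,4-dihydroxyphenyl)ethanone F4. MOMCl and K2CO3 in acetone should give 1-[5-bromo-2-hydroxy-4-(methoxymethoxy)phenyl]ethanone F5. The same γ-selective Suzuki–Miyaura coupling with 3-methylbut-2-enylboronic acid pinacol ester should deliver 6. Steps 1 to 4 then fall away.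

**Further compounds**

F1 | step 20 | 2-(2,4-dihydroxyphenyl)-1-[2-hydroxy-4-(methoxymethoxy)-5-(2-methylbut-3-en-2-yl)phenyl]-3-{2,4-bis(methoxymethoxy)-5-[7-(methoxymethoxy)-6-(2-methylbut-3-en-2-yl)-2-oxo-2H-chromen-3-yl]phenyl}propane-1,3-dione | O=C(c1cc(C(C)(C)C=C)c(OCOC)cc1O)C(c1ccc(O)cc1O)C(=O)c1cc(-c2cc3cc(C(C)(C)C=C)c(OCOC)cc3oc2=O)c(OCOC)cc1OCOC
F2 | step 7 | 5-bromo-2,4-dihydroxybenzaldehyde | O=Cc1cc(Br)c(O)cc1O
F3 | step 7 | 5-bromo-2-hydroxy-4-(methoxymethoxy)benzaldehyde | O=Cc1cc(Br)c(OCOC)cc1O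
F4 | step 3 | 1-(5-bromo-2,4-dihydroxyphenyl)ethanone | CC(=O)c1cc(Br)c(O)cc1O
F5 | step 3 | 1-[5-bromo-2-hydroxy-4-(methoxymethoxy)phenyl]ethanone | CC(=O)c1cc(Br)c(OCOC)cc1O
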